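**Retrosynthetic overview**

1. Feature used: in ring A the oxygens at C2' and C4' flank C3', the carbon that carries pyran carbon C4. This 1,3-dioxygen pattern with a nucleophilic central carbon is that of cyclohexane-1,3-dione (1), so ring A is carried as this saturated surrogate.
2. Key disconnection: ring C is cut at C3'–C4 and O1–C2, back to 1 and prenal (2). Forward, Knoevenagel condensation and oxa-6π electrocyclisation give dihydrochromenone 4.
3. The C1'–C(=O) bond is cut next: the kinetic C6 enolate of 4 is C-acylated with a ring B cinnamoyl imidazolide, built from 4-hydroxybenzaldehyde (5) and prenyl bromide (6) as compound 13.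
4. The aromatic unsaturation of ring A is cut last: β-diketone 14 is selenenylated at C6, and selenoxide elimination with tautomerisation gives 18; desilylation gives paratocarpin B (19).
5. Ring order: ring B is bought aromatic, ring C is closed first (step 1), ring A becomes aromatic last (step 8).

Key step: step 1

Remark: enolates, phenoxides and carboxylates formed by plain proton transfer are treated as salt forms of their parent compounds and carry no number of their own; β-diketone 14 is drawn as its diketo tautomer although the enol should predominate. TBS = tert-butyldimethylsilyl, prenyl = 3-methylbut-2-en-1-yl.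

**Route**

Step 1
Reactants: 1 cyclohexane-1,3-dione; 2 prenal (3-methylbut-2-enal)
Product: 4 2,2-dimethyl-7,8-dihydro-2H-chromen-5(6H)-one, via oxatriene 3 (not isolated)
Conditions: ethylenediammonium diacetate (10 mol %), CH2Cl2, rt
Reagents that add atoms: none
Why: The ammonium acetate catalyst condenses with 2 to an unsaturated iminium ion, the enol of 1 adds through its central carbon in a 1,2 sense, and loss of the amine leaves the 2-alkylidene-1,3-dione 3, which is a 1-oxatriene (Knoevenagel condensation, making the C3'–C4 bond). Thermal disrotatory oxa-6π electrocyclisation of 3 then joins a dione oxygen to the dimethyl-bearing terminus (O1–C2 bond) and closes ring C as a six-membered 2H-pyran. The closest known reaction type is the amine-catalysed formal (3+3) annulation of cyclic 1,3-diketones with enals, of which this pair is a standard case. No stereocentre is formed, because C2 carries two methyl groups. The step needs 1,2- over 1,4-addition to the enal and ring closure over a second addition of 1 to 3; the β,β-dimethyl terminus of 2 blocks conjugate attack, iminium activation directs the carbon nucleophile to C1, and the electrocyclisation is intramolecular. Ring-fusion regiochemistry is not in question, since 1 is symmetric and either carbonyl oxygen gives the same pyran.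

Step 2
Reactants: 5 4-hydroxybenzaldehyde; 6 prenyl bromide (1-bromo-3-methylbut-2-ene)
Product: 7 4-hydroxy-3-(3-methylbut-2-en-1-yl)benzaldehyde
Conditions: KOH (1.0 equiv), H2O, rt, 6 added dropwise
Reagents that add atoms: none
Why: Ortho C-alkylation of the ambident phenoxide: in water the oxygen is hydrogen-bonded, so the allylic bromide should be attacked by the ortho carbon at its primary terminus (SN2, linear prenyl group), and 7 should be separable by chromatography from the O-prenyl ether and unchanged 5.

Step 3
Reactants: 7 4-hydroxy-3-prenylbenzaldehyde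
Product: 9 (E)-3-(4-hydroxy-3-prenylphenyl)prop-2-enoic acid, via arylidenemalonic acid 8 (not isolated)
Conditions: malonic acid (2 equiv), piperidine (0.1 equiv), pyridine, 80 °C; cold dilute HCl work-up
Reagents that add atoms: malonic acid, OC(=O)CC(=O)O
Why: Knoevenagel condensation in the Doebner modification: the piperidine-derived iminium of 7 condenses with malonic acid to 8, which loses CO2 in hot pyridine to give the conjugated acid with the thermodynamically preferred E double bond, the free phenol and prenyl group being inert to these weakly basic conditions.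

Step 4
Reactants: 9 (E)-3-(4-hydroxy-3-prenylphenyl)prop-2-enoic acid
Product: 11 (E)-3-(4-TBSO-3-prenylphenyl)prop-2-enoic acid, via bis-silyl compound 10 (not isolated)
Conditions: TBSCl (2.3 equiv), imidazole (5 equiv), DMF, rt; then AcOH/THF/H2O, rt
Reagents that add atoms: tert-butyldimethylsilyl chloride (TBSCl), CC(C)(C)[Si](C)(C)Cl
Why: Imidazole-mediated silylation converts both the phenol and the carboxylic acid, and the silyl ester of 10, far more labile than the aryl silyl ether, should be hydrolysed selectively by aqueous acetic acid (phenol protection against the strong bases of steps 6 and 7).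

Step 5
Reactants: 11 (E)-3-(4-TBSO-3-prenylphenyl)prop-2-enoic acid
Product: 13 (E)-1-(1H-imidazol-1-yl)-3-(4-TBSO-3-prenylphenyl)prop-2-en-1-one, via mixed anhydride 12 (not isolated)
Conditions: 1,1'-carbonyldiimidazole (1.05 equiv), CH2Cl2, rt; cold water wash, dried
Reagents that add atoms: 1,1'-carbonyldiimidazole (CDI), O=C(n1ccnc1)n1ccnc1
Why: Carboxyl activation with carbonyldiimidazole: the acid adds to the reagent to give mixed anhydride 12, which the liberated imidazole attacks with loss of CO2 to give the isolable N-acylimidazole, and free imidazole is washed out because it would protonate the enolate of step 6.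

Step 6
Reactants: 4 2,2-dimethyl-7,8-dihydro-2H-chromen-5(6H)-one (2.1 equiv); 13 cinnamoyl imidazolide (1.0 equiv)
Product: 14 6-[(E)-3-(4-TBSO-3-prenylphenyl)prop-2-enoyl]-2,2-dimethyl-7,8-dihydro-2H-chromen-5(6H)-one
Conditions: LiN(i-Pr)2 (2.0 equiv), THF, −78 °C; then 13, −78 → −20 °C; aq NH4Cl
Reagents that add atoms: none
Why: Claisen-type C-acylation of a kinetic lithium enolate: LiN(i-Pr)2 at −78 °C removes the α′ proton at C6 next to the ketone of the vinylogous ester rather than the γ proton at C8, the hard lithium enolate should attack the activated N-acylimidazole carbonyl (1,2) in preference to the β-carbon, and the second equivalent of enolate (or the released imidazolide) holds 14 as its unreactive lithium diketonate until work-up; the C6 centre is enolisable and needs no control, and surplus 4 is recovered.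

Step 7
Reactants: 14 6-cinnamoyl β-diketone
Product: 15 6-[(E)-3-(4-TBSO-3-prenylphenyl)prop-2-enoyl]-2,2-dimethyl-6-(phenylselanyl)-7,8-dihydro-2H-chromen-5(6H)-one
Conditions: NaH (1.1 equiv), THF, 0 °C; then PhSeCl (1.05 equiv), −78 → 0 °C
Reagents that add atoms: phenylselenyl chloride, Cl[Se]c1ccccc1
Why: α-Selenenylation of a β-dicarbonyl enolate: the sodium enolate of 14 is nucleophilic at C6 between the two carbonyls and should capture PhSeCl at low temperature much faster than the prenyl or pyran double bonds do, giving the quaternary selenide as a racemate whose stereocentre is removed in step 8.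

Step 8
Reactants: 15 C6 phenylselanyl diketone
Product: 18 (E)-3-(4-TBSO-3-prenylphenyl)-1-(5-hydroxy-2,2-dimethyl-2H-chromen-6-yl)prop-2-en-1-one, via selenoxide 16 (not isolated), via dienone 17 (not isolated)
Conditions: mCPBA (1.0 equiv), CH2Cl2, −78 °C, then warm to 0 °C; prompt aq NaHCO3/Na2S2O3 wash
Reagents that add atoms: none
Why: Selenide oxidation and selenoxide syn-elimination: the peracid oxidises selenium far faster than any alkene at −78 °C, selenoxide 16 can eliminate only towards C7–H (the other neighbours of C6 are carbonyl carbons), and the cross-conjugated dienone 17, which has a CH2 at C8, tautomerises to the hydrogen-bonded ortho-acyl phenol, making ring A aromatic.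

Step 9
Reactants: 18 TBS-protected paratocarpin B
Product: 19 paratocarpin B, (E)-1-(5-hydroxy-2,2-dimethyl-2H-chromen-6-yl)-3-(4-hydroxy-3-prenylphenyl)prop-2-en-1-one
Conditions: Bu4NF (1.1 equiv), AcOH (1.1 equiv), THF, 0 °C
Reagents that add atoms: none
Why: Fluoride-induced cleavage of the aryl silyl ether, buffered with acetic acid so that no free phenoxide base is present to promote oxa-Michael closure of the 2′-hydroxychalcone to a flavanone; the E enone, the prenyl group and the chromene should be untouched.

**Compound list**

1 | cyclohexane-1,3-dione | O=C1CCCC(=O)C1 | starting material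
2 | prenal (3-methylbut-2-enal) | CC(C)=CC=O | starting material
3 | 2-(3-methylbut-2-en-1-ylidene)cyclohexane-1,3-dione (1-oxatriene) | CC(C)=CC=C1C(=O)CCCC1=O | intermediate
4 | 2,2-dimethyl-7,8-dihydro-2H-chromen-5(6H)-one | CC1(C)C=CC2=C(CCCC2=O)O1 | intermediate
5 | 4-hydroxybenzaldehyde | O=Cc1ccc(O)cc1 | starting material
6 | prenyl bromide (1-bromo-3-methylbut-2-ene) | CC(C)=CCBr | starting material
7 | 4-hydroxy-3-(3-methylbut-2-en-1-yl)benzaldehyde | CC(C)=CCc1cc(C=O)ccc1O | intermediate
8 | 2-[[4-hydroxy-3-(3-methylbut-2-en-1-yl)phenyl]methylidene]propanedioic acid | CC(C)=CCc1cc(C=C(C(=O)O)C(=O)O)ccc1O | intermediate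
9 | (E)-3-[4-hydroxy-3-(3-methylbut-2-en-1-yl)phenyl]prop-2-enoic acid | CC(C)=CCc1cc(/C=C/C(=O)O)ccc1O | intermediate
10 | tert-butyldimethylsilyl (E)-3-[4-(tert-butyldimethylsilyloxy)-3-(3-methylbut-2-en-1-yl)phenyl]prop-2-enoate | CC(C)=CCc1cc(/C=C/C(=O)O[Si](C)(C)C(C)(C)C)ccc1O[Si](C)(C)C(C)(C)C | intermediate
11 | (E)-3-[4-(tert-butyldimethylsilyloxy)-3-(3-methylbut-2-en-1-yl)phenyl]prop-2-enoic acid | CC(C)=CCc1cc(/C=C/C(=O)O)ccc1O[Si](C)(C)C(C)(C)C | intermediate
12 | mixed anhydride of acid 11 with imidazole-1-carboxylic acid | CC(C)=CCc1cc(/C=C/C(=O)OC(=O)n2ccnc2)ccc1O[Si](C)(C)C(C)(C)C | intermediate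
13 | (E)-1-(1H-imidazol-1-yl)-3-[4-(tert-butyldimethylsilyloxy)-3-(3-methylbut-2-en-1-yl)phenyl]prop-2-en-1-one | CC(C)=CCc1cc(/C=C/C(=O)n2ccnc2)ccc1O[Si](C)(C)C(C)(C)C | intermediate
14 | 6-[(E)-3-[4-(tert-butyldimethylsilyloxy)-3-(3-methylbut-2-en-1-yl)phenyl]prop-2-enoyl]-2,2-dimethyl-7,8-dihydro-2H-chromen-5(6H)-one (diketo tautomer, C6 not defined) | CC(C)=CCc1cc(/C=C/C(=O)C2CCC3=C(C=CC(C)(C)O3)C2=O)ccc1O[Si](C)(C)C(C)(C)C | intermediate
15 | 6-[(E)-3-[4-(tert-butyldimethylsilyloxy)-3-(3-methylbut-2-en-1-yl)phenyl]prop-2-enoyl]-2,2-dimethyl-6-(phenylselanyl)-7,8-dihydro-2H-chromen-5(6H)-one (racemic) | CC(C)=CCc1cc(/C=C/C(=O)C2([Se]c3ccccc3)CCC3=C(C=CC(C)(C)O3)C2=O)ccc1O[Si](C)(C)C(C)(C)C | intermediate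
16 | Se-oxide of 15 (6-benzeneseleninyl compound) | CC(C)=CCc1cc(/C=C/C(=O)C2([Se](=O)c3ccccc3)CCC3=C(C=CC(C)(C)O3)C2=O)ccc1O[Si](C)(C)C(C)(C)C | intermediate
17 | 6-[(E)-3-[4-(tert-butyldimethylsilyloxy)-3-(3-methylbut-2-en-1-yl)phenyl]prop-2-enoyl]-2,2-dimethyl-2H-chromen-5(8H)-one | CC(C)=CCc1cc(/C=C/C(=O)C2=CCC3=C(C=CC(C)(C)O3)C2=O)ccc1O[Si](C)(C)C(C)(C)C | intermediate
18 | (E)-3-[4-(tert-butyldimethylsilyloxy)-3-(3-methylbut-2-en-1-yl)phenyl]-1-(5-hydroxy-2,2-dimethyl-2H-chromen-6-yl)prop-2-en-1-one | CC(C)=CCc1cc(/C=C/C(=O)c2ccc3c(c2O)C=CC(C)(C)O3)ccc1O[Si](C)(C)C(C)(C)C | intermediate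
19 | paratocarpin B, (E)-1-(5-hydroxy-2,2-dimethyl-2H-chromen-6-yl)-3-[4-hydroxy-3-(3-methylbut-2-en-1-yl)phenyl]prop-2-en-1-one | CC(C)=CCc1cc(/C=C/C(=O)c2ccc3c(c2O)C=CC(C)(C)O3)ccc1O | target

**Step count**

Total: 9 steps. Longest linear sequence: 8 steps (steps 2 to 9, from 4-hydroxybenzaldehyde); step 1 is a one-step side branch.

**Steps most likely to fail, with fallbacks**

Step 6. The enolate may add in a conjugate sense to the cinnamoyl unit, acylate on oxygen, or be quenched by proton transfer before acylation is complete. The fallback replaces the Claisen-type acylation by aldol addition and oxidation; it sets out from 13 and 4 and returns at 14. Imidazolide 13 is reduced with i-Bu2AlH (1.1 equiv, CH2Cl2, −78 °C) to the enal (E)-3-[4-(tert-butyldimethylsilyloxy)-3-(3-methylbut-2-en-1-yl)phenyl]prop-2-enal F1. The lithium enolate of 4 (LiN(i-Pr)2, THF, −78 °C) should add 1,2 to the aldehyde of F1 and give the β-hydroxy ketone 6-[(E)-1-hydroxy-3-[4-(tert-butyldimethylsilyloxy)-3-(3-methylbut-2-en-1-yl)phenyl]prop-2-en-1-yl]-2,2-dimethyl-7,8-dihydro-2H-chromen-5(6H)-one F2 as a diastereomer mixture, which does not matter. Dess–Martin periodinane (NaHCO3, CH2Cl2, rt) oxidises the allylic alcohol of F2 to β-diketone 14, and the route continues with step 7.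

Step 8. The selenenic acid released in the elimination, or the peracid, may add to the prenyl or pyran double bond, and the oxidation may run past the selenoxide; step 7 shares the concern about electrophilic selenium. The fallback is a direct quinone dehydrogenation without selenium; it sets out from 14, replaces steps 7 and 8, and returns at 18. DDQ (1.1 equiv, 1,4-dioxane, rt to 60 °C) should abstract hydride from C7 of the enolised β-diketone, and the resulting dienone tautomerises to phenol 18; this fallback makes no compound outside the list (F0).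

Step 2. The ambident phenoxide may be alkylated on oxygen or twice on carbon, so conversion to 7 may be poor. The fallback is halogenation followed by cross-coupling; it sets out from 5 and returns at 7. N-Iodosuccinimide (1.0 equiv, AcOH, rt) iodinates ortho to the hydroxyl and gives 4-hydroxy-3-iodobenzaldehyde F3. Stille coupling of F3 with tributyl(3-methylbut-2-en-1-yl)stannane (Pd(PPh3)4 5 mol %, DMF, 90 °C) should transfer the prenyl group without allylic transposition and give 7, from which step 3 follows.

**Further compounds**

F1 | step 6 | (E)-3-[4-(tert-butyldimethylsilyloxy)-3-(3-methylbut-2-en-1-yl)phenyl]prop-2-enal | CC(C)=CCc1cc(/C=C/C=O)ccc1O[Si](C)(C)C(C)(C)C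
F2 | step 6 | 6-[(E)-1-hydroxy-3-[4-(tert-butyldimethylsilyloxy)-3-(3-methylbut-2-en-1-yl)phenyl]prop-2-en-1-yl]-2,2-dimethyl-7,8-dihydro-2H-chromen-5(6H)-one (diastereomer mixture) | CC(C)=CCc1cc(/C=C/C(O)C2CCC3=C(C=CC(C)(C)O3)C2=O)ccc1O[Si](C)(C)C(C)(C)C
F0 | step 8 | none | none
F3 | step 2 | 4-hydroxy-3-iodobenzaldehyde | O=Cc1ccc(O)c(I)c1
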